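## Analysis of the target

Target 20 is an achiral 20-membered cyclophane in which two benzene rings are joined twice, by a diaryl ether oxygen and by an unbranched chain of twelve methylene groups. Ring A is 1,3,5-trisubstituted (free hydroxyl, ether oxygen, chain), while ring B carries the ether oxygen at C1 between free hydroxyls at C2 and C6 and the chain at C4. There is no stereocentre, and a ring of this size with a flexible chain should not hold planar chirality. The sensitive part is ring B, a pyrogallol mono-aryl ether that oxidises easily in base and air once its hydroxyls are free. The difficulties are the diaryl ether (its ring B carbon is flanked by two oxygen substituents), the closure of a large ring, and the near-identity of the two arenes. The strategy rests on that near-identity: ring A is a 5-alkylresorcinol with one oxygen arylated, and ring B is a 5-alkylresorcinol that has gained the ether oxygen at its C2. In both rings the oxygens are meta to each other and to the chain, which is the pattern of an aldol-folded tetraketide. The two chain-bearing ring carbons and the twelve methylenes between them are the C14 skeleton of tetradecanedioic acid 1.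

## Retrosynthetic reasoning

**20 from 19.** The last operation only frees the three phenols. In 19, ring A carries one methyl ether and ring B carries one methyl ether and one methoxymethyl ether. The ethers are kept to the end because ring B is oxidation-prone once free and because the lithiation and the ether-forming step are run in strong base.

**19 from 18.** The bond cut is the one between the ether oxygen and ring B C1, the carbon para to the chain. It is cut on the ring B side because ring A already owns this oxygen as a fold-derived phenol. The ring B carbon is a C–H between two oxygen substituents and can be addressed selectively. A direct dehydrogenative union of a free ring A phenol with that C–H would be shorter. No laboratory method, however, controls O–C against C–C coupling between two resorcinol rings. The polarity is therefore fixed in 18: phenol on ring A as nucleophile, aryl iodide on ring B as electrophile. The forward reaction has to close a 20-membered ring at a hindered iodide.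

**18 from 16 from 15.** The iodine is placed by deprotonation between the two ring B oxygens. This needs both as ethers, one of them a strongly directing methoxymethyl ether, while ring A keeps its free phenol. Compound 15 is twofold symmetric with one phenol per ring, so the rings can only be told apart statistically, by attaching a single methoxymethyl group (16). This is the cost of building both rings at once. It is placed where the three components of the mixture differ clearly in polarity and both unwanted ones return to 15.

**15 from 13 from 12.** Within each ring the two oxygens are differentiated without statistics. In 12 each ring has an ester ortho to one hydroxyl and para to the other, so only the para hydroxyl is methylated (13). Hydrolysis and decarboxylation then remove the ester carbon. The ester left by the ring synthesis thus serves once as a control element before it is excised.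

**12 from 9.** Each benzene ring is opened at the bond between the ester-bearing carbon and the chain-bearing carbon. This exposes at each end a linear 3,5,7-trioxo ester (11) whose alternating carbonyls map onto the meta oxygen–oxygen–alkyl pattern. The chain-bearing ring carbons are the two former carboxyl carbons of 1. The reactive ester terminus is stored as a dioxinone in 9 and is released through the acylketene 10. The forward step has to fold both ends in the aldol sense and aromatise them in one flask.

**9 from 7 and 3.** The two bonds cut join each chain carbonyl carbon to its neighbouring methylene on the dioxinone side. The disconnection is twofold, so two molecules of 7 are joined to one molecule of 3, one at each amide group. The dianion of 7 supplies the nucleophilic terminal carbon and the bis(N-methoxy-N-methylamide) 3 supplies both acyl groups. An amide of this type is chosen because its adduct does not collapse until work-up, which lets both ends react in one flask.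

**7 from 4 and 5; 3 from 1.** Keto-dioxinone 7 comes from acylation of the dienolate of 4 with 5, and 3 comes from amidation of 1.

## Alternatives that were turned down

**Alternative 1:** The chain is disconnected at the bond between its two carbons nearest ring B, after the diaryl ether has been made intermolecularly. The macrocycle is first closed through sulfur and oxidised to the 21-membered benzyl alkyl sulfone A2. A Ramberg–Bäcklund reaction (KOH on alumina, CBr2F2) then contracts A2 to the 20-membered styrene-type alkene A1, which is hydrogenated and demethylated to 20.
- For: the hindered ether is made between two small arenes without dilution constraints or a statistical step. Sulfur alkylation is among the most dependable large-ring closures, the loss of SO2 is irreversible, and the alkene geometry does not matter.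
- Against: two differently functionalised arenes have to be built separately and linearly. Sulfur is introduced, oxidised and expelled without leaving an atom in 20. The in situ halogenation must take the benzylic position beside an electron-rich trioxygenated ring. Hydrogenation and three demethylations follow.
- Comparison: it is stronger on the ether bond and on the macrocyclisation. The chosen route offers instead both arenes and every carbon of the skeleton in four steps from a C14 diacid and a C4 dioxinone. It pays with one statistical protection and a harder ether closure.

**Alternative 2:** Ring A itself is disconnected, in precursor A4. This is a 3-substituted cyclobutenone tethered through the twelve-carbon chain to ring B, which carries an ethynyl ether between its two methoxy groups. Heating opens the cyclobutenone to a vinylketene, which adds the alkynyl ether. Four-electron opening and six-electron closure then form three ring A bonds, and tautomerisation gives A3, which is 20 with the ring B hydroxyls methylated. The bonds formed run from the hydroxyl-bearing carbon to both neighbouring CH carbons, and from the ether-bearing carbon to the CH next to the chain-bearing carbon.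
- For: the ether oxygen comes from a ring B phenol by plain O-functionalisation. The meta pattern of ring A is dictated by the polarity of the alkynyl ether, no reagent is needed, and A3 is one deprotection from 20.
- Against: the ketene–alkyne cycloaddition must act as the macrocyclising event across a long tether, where ketene dimerisation and intermolecular annulation compete. Aryl ethynyl ethers flanked by two methoxy groups are hard to make and thermally fragile.
- Comparison: it is stronger on polarity control and on the brevity of the endgame. It is weaker because its key step has no counterpart as a large-ring closure, whereas the chosen key step runs a well-understood aromatisation twice at independent sites.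

**Alternative 3:** The ether is disconnected between the oxygen and ring A, with ring A at the oxidation level of a cyclohexenone. In A6 a 3-chlorocyclohex-2-enone is tethered to a 2,6-dimethoxyphenol unit (ring B). K2CO3 at high dilution lets the phenoxide add to C3 and expel chloride, giving the macrocyclic 3-aryloxycyclohexenone A5 (racemic). A5 is then dehydrogenated to the phenol and demethylated.
- For: the C–O bond forms without a metal by addition–elimination at a strongly electrophilic carbon, which tolerates the hindered phenoxide better than an aryl halide coupling. The polarity is unambiguous.
- Against: ring A arrives one oxidation level short, and the dehydrogenation of A5 must spare the electron-rich ring B and the benzylic positions. A stereocentre of no use is made and erased. The arene–chain–enone precursor has to be assembled linearly.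
- Comparison: it is stronger at the ether-forming step itself. The chosen route offers redox neutrality and step economy, since both rings are aromatic at the correct oxidation level after one operation.

Key step: step 4

Remark on the chemistry: 20 is treated as conformationally mobile and without stereoisomers. The single statistical step (step 7) is accepted as the cost of building both rings at once.

## Route

Step 1
Reactants: 1 tetradecanedioic acid
Product: 3 N1,N14-dimethoxy-N1,N14-dimethyltetradecanediamide, via bis(acylimidazole) 2 (not isolated)
Conditions: CDI, CH2Cl2/THF, rt; then MeNH(OMe)·HCl, rt
Reagents that add atoms: N,O-dimethylhydroxylamine hydrochloride, CNOC.Cl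
Why: Activation of a carboxylic acid as its acyl imidazolide followed by aminolysis is the standard one-flask amidation; the two termini are equivalent and react independently.

Step 2
Reactants: 4 2,2,6-trimethyl-4H-1,3-dioxin-4-one; 5 acetyl chloride
Product: 7 2,2-dimethyl-6-(2-oxopropyl)-4H-1,3-dioxin-4-one, via lithium dienolate 6 (not isolated)
Conditions: LiN(SiMe3)2, THF, −78 °C (2 equiv of 6 per 5); then 5, −78 °C; aq. HCl
Reagents that add atoms: none
Why: Deprotonation of the 6-methyl group gives a dienolate that is C-acylated at the exocyclic carbon (Claisen-type acylation). Two equivalents of dienolate per acid chloride are used because the product is more acidic than 4; the excess 4 is recovered.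

Step 3
Reactants: 7 2,2-dimethyl-6-(2-oxopropyl)-4H-1,3-dioxin-4-one (two molecules for each molecule of 3); 3 N1,N14-dimethoxy-N1,N14-dimethyltetradecanediamide
Product: 9 6,6'-(2,4,17,19-tetraoxoicosane-1,20-diyl)bis(2,2-dimethyl-4H-1,3-dioxin-4-one), via dilithium dianion 8 (not isolated)
Conditions: 7 (2.6 equiv), LiN(i-Pr)2 (5.2 equiv), THF, −78 to −40 °C; then 3 (1.0 equiv), −78 to −20 °C; aq. HCl to pH 3
Reagents that add atoms: 2,2-dimethyl-6-(2-oxopropyl)-4H-1,3-dioxin-4-one (the second molecule of 7), CC(=O)CC1=CC(=O)OC(C)(C)O1
Why: Each of the two amide groups of 3 is acylated by one molecule of dianion 8 at its terminal, most basic carbon (Claisen-type acylation of a dianion), so two molecules of 7 are consumed and two molecules of N,O-dimethylhydroxylamine are released for each molecule of 9. The N-methoxy-N-methylamide holds each chelated tetrahedral adduct until work-up, so no acidic 1,3-diketone is present to quench the remaining dianion and no over-addition occurs. The slight excess of 7 drives both termini to completion and is recovered.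

Step 4
Reactants: 9 6,6'-(2,4,17,19-tetraoxoicosane-1,20-diyl)bis(2,2-dimethyl-4H-1,3-dioxin-4-one)
Product: 12 dimethyl 6,6'-(dodecane-1,12-diyl)bis(2,4-dihydroxybenzoate), via bis(acylketene) 10 (not isolated), via bis(triketo ester) 11 (not isolated)
Conditions: MeOH (excess), PhMe, 110 °C (sealed); then Cs2CO3, MeOH, rt; then HCl/MeOH, rt
Reagents that add atoms: methanol, CO
Why: Each dioxinone undergoes a thermal retro-[4+2] reaction that expels acetone and leaves an acylketene (10), which methanol captures as a β-keto ester, so that each chain end becomes a methyl 3,5,7-trioxoalkanoate (11). Cs2CO3 then equilibrates the enolates, and the C2 enolate adds to the C7 ketone, the carbonyl carbon that carries the twelve-carbon chain, in a 6-(enolendo)-exo-trig aldol closure; this is the mode of closure for both rings and forms in each the bond between the ester-bearing and the chain-bearing carbon. One molecule of water is lost from each aldol adduct and acid completes the enolisation of the C3 and C5 carbonyls to the two phenols, so each ring aromatises by one dehydration and two tautomerisations. The closest known reaction type is the thermolysis, alcohol trapping and base-mediated aldol aromatisation of a single diketo-dioxinone to a resorcylate; here it is run at two termini that are insulated from each other by twelve methylenes and should react independently. No stereocentre survives, since the carbinol carbon formed in the aldol step becomes an aromatic carbon. The step needs the C2-to-C7 aldol fold over the C6-to-C1 Claisen fold (an acylphloroglucinol) and over O-cyclisation to pyranones. C2 is not the most acidic site, since C4 and C6 lie between two ketones, but under carbonate all enolates interconvert and only the C2-to-C7 addition attacks a ketone through a six-membered transition state and is then drained irreversibly by aromatisation, whereas the Claisen fold would have to expel methoxide from an ester and the pyranone pathways are acid- and heat-driven. Excess methanol during the thermolysis keeps the ketene from being captured by its own enol oxygen.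

Step 5
Reactants: 12 dimethyl 6,6'-(dodecane-1,12-diyl)bis(2,4-dihydroxybenzoate)
Product: 13 dimethyl 6,6'-(dodecane-1,12-diyl)bis(2-hydroxy-4-methoxybenzoate)
Conditions: MeI (2.2 equiv), K2CO3, acetone, rt
Reagents that add atoms: iodomethane, CI
Why: In each ring the hydroxyl para to the ester is free and the more acidic, while the ortho hydroxyl is held in a hydrogen bond to the ester carbonyl. Williamson methylation with a slight excess of MeI should therefore stop at one ether per ring.

Step 6
Reactants: 13 dimethyl 6,6'-(dodecane-1,12-diyl)bis(2-hydroxy-4-methoxybenzoate)
Product: 15 3,3'-(dodecane-1,12-diyl)bis(5-methoxyphenol), via diacid 14 (not isolated)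
Conditions: KOH, DMSO/H2O, 100 °C; aq. HCl to pH 1; then DMSO, 140 °C
Reagents that add atoms: none
Why: Hydroxide hydrolyses the hindered salicylate esters. The 2-hydroxy-4-methoxybenzoic acids then lose CO2 on heating by ipso-protonation at a carbon that is ortho to the hydroxyl and para to the methoxy group (protodecarboxylation of an electron-rich salicylic acid).

Step 7
Reactants: 15 3,3'-(dodecane-1,12-diyl)bis(5-methoxyphenol)
Product: 16 3-methoxy-5-{12-[3-methoxy-5-(methoxymethoxy)phenyl]dodecyl}phenol
Conditions: NaH (1 equiv), MOMCl (1 equiv), THF/DMF, 0 °C to rt
Reagents that add atoms: chloromethyl methyl ether, COCCl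
Why: The two phenols are equivalent and remote, so one equivalent of base and chloride should give a statistical mixture with the mono-ether as the largest single component (O-alkylation of a phenoxide). It is separated by polarity from unreacted 15 and from doubly protected material, both of which are returned to 15.

Step 8
Reactants: 16 3-methoxy-5-{12-[3-methoxy-5-(methoxymethoxy)phenyl]dodecyl}phenol
Product: 18 3-{12-[4-iodo-3-methoxy-5-(methoxymethoxy)phenyl]dodecyl}-5-methoxyphenol, via dilithio species 17 (not isolated)
Conditions: n-BuLi (2.3 equiv), THF, 0 °C; then ICH2CH2I, −78 °C to rt; aq. NH4Cl
Reagents that add atoms: 1,2-diiodoethane, ICCI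
Why: The first equivalent of n-BuLi forms the lithium phenoxide of ring A, which deactivates that ring. The second removes the proton between the methoxymethoxy and methoxy groups of ring B (directed ortho-metalation by two cooperating groups). The aryllithium is iodinated by 1,2-diiodoethane, a mild iodine donor that should leave the phenoxide untouched.

Step 9
Reactants: 18 3-{12-[4-iodo-3-methoxy-5-(methoxymethoxy)phenyl]dodecyl}-5-methoxyphenol
Product: 19 1^5,3^2-dimethoxy-3^6-(methoxymethoxy)-2-oxa-1(1,3),3(1,4)-dibenzenacyclopentadecaphane (20 with the ring A hydroxyl and one ring B hydroxyl as methyl ethers and the other ring B hydroxyl as its methoxymethyl ether)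
Conditions: CuI (30 mol%), picolinic acid (60 mol%), K3PO4, DMSO, 100 °C, slow addition of 18 (final 2 mM)
Reagents that add atoms: none
Why: Ullmann-type diaryl ether synthesis, in which the copper phenoxide of ring A couples with the aryl iodide of ring B. The flanking oxygen substituents hinder the iodide but can also coordinate copper, and the picolinate ligand is suited to hindered partners. Slow addition keeps the substrate dilute while the catalyst stays concentrated, which favours the unstrained 20-membered ring over oligomers.

Step 10
Reactants: 19 the protected macrocycle
Product: 20 2-oxa-1(1,3),3(1,4)-dibenzenacyclopentadecaphane-1^5,3^2,3^6-triol (the target)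
Conditions: BBr3, CH2Cl2, −78 °C to rt; then MeOH, H2O
Reagents that add atoms: none
Why: BBr3 cleaves the two aryl methyl ethers and the methoxymethyl ether by coordination to oxygen and bromide attack at the alkyl carbon (Lewis acid ether cleavage). The diaryl ether has no sp3 carbon on oxygen and should not be touched.

## Compound list

1 | tetradecanedioic acid | OC(=O)CCCCCCCCCCCCC(=O)O | starting material
2 | 1,14-di(1H-imidazol-1-yl)tetradecane-1,14-dione | O=C(CCCCCCCCCCCCC(=O)n1ccnc1)n1ccnc1 | intermediate (not isolated)
3 | N1,N14-dimethoxy-N1,N14-dimethyltetradecanediamide | CON(C)C(=O)CCCCCCCCCCCCC(=O)N(C)OC | intermediate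
4 | 2,2,6-trimethyl-4H-1,3-dioxin-4-one | CC1=CC(=O)OC(C)(C)O1 | starting material
5 | acetyl chloride | CC(=O)Cl | starting material
6 | lithium 2,2-dimethyl-6-methylidene-6H-1,3-dioxin-4-olate (dienolate of 4) | [Li+].C=C1C=C([O-])OC(C)(C)O1 | intermediate (not isolated)
7 | 2,2-dimethyl-6-(2-oxopropyl)-4H-1,3-dioxin-4-one | CC(=O)CC1=CC(=O)OC(C)(C)O1 | intermediate
8 | dilithium dianion of 7 (bis-enolate) | [Li+].[Li+].C=C([O-])C=C1C=C([O-])OC(C)(C)O1 | intermediate (not isolated)
9 | 6,6'-(2,4,17,19-tetraoxoicosane-1,20-diyl)bis(2,2-dimethyl-4H-1,3-dioxin-4-one) | CC1(C)OC(=O)C=C(CC(=O)CC(=O)CCCCCCCCCCCCC(=O)CC(=O)CC2=CC(=O)OC(C)(C)O2)O1 | intermediate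
10 | 3,5,7,20,22,24-hexaoxohexacosa-1,25-diene-1,26-dione (bis(acylketene)) | O=C=CC(=O)CC(=O)CC(=O)CCCCCCCCCCCCC(=O)CC(=O)CC(=O)C=C=O | intermediate (not isolated)
11 | dimethyl 3,5,7,20,22,24-hexaoxohexacosanedioate (bis(triketo ester)) | COC(=O)CC(=O)CC(=O)CC(=O)CCCCCCCCCCCCC(=O)CC(=O)CC(=O)CC(=O)OC | intermediate (not isolated)
12 | dimethyl 6,6'-(dodecane-1,12-diyl)bis(2,4-dihydroxybenzoate) | COC(=O)c1c(O)cc(O)cc1CCCCCCCCCCCCc1cc(O)cc(O)c1C(=O)OC | intermediate
13 | dimethyl 6,6'-(dodecane-1,12-diyl)bis(2-hydroxy-4-methoxybenzoate) | COC(=O)c1c(O)cc(OC)cc1CCCCCCCCCCCCc1cc(OC)cc(O)c1C(=O)OC | intermediate
14 | 6,6'-(dodecane-1,12-diyl)bis(2-hydroxy-4-methoxybenzoic acid) | OC(=O)c1c(O)cc(OC)cc1CCCCCCCCCCCCc1cc(OC)cc(O)c1C(=O)O | intermediate (not isolated)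
15 | 3,3'-(dodecane-1,12-diyl)bis(5-methoxyphenol) | COc1cc(O)cc(c1)CCCCCCCCCCCCc1cc(O)cc(OC)c1 | intermediate
16 | 3-methoxy-5-{12-[3-methoxy-5-(methoxymethoxy)phenyl]dodecyl}phenol | COCOc1cc(OC)cc(c1)CCCCCCCCCCCCc1cc(O)cc(OC)c1 | intermediate
17 | dilithio derivative of 16 (lithium phenoxide on ring A, lithium on ring B between the two ether oxygens) | COCOc1cc(CCCCCCCCCCCCc2cc(O[Li])cc(OC)c2)cc(OC)c1[Li] | intermediate (not isolated)
18 | 3-{12-[4-iodo-3-methoxy-5-(methoxymethoxy)phenyl]dodecyl}-5-methoxyphenol | COCOc1cc(CCCCCCCCCCCCc2cc(O)cc(OC)c2)cc(OC)c1I | intermediate
19 | 1^5,3^2-dimethoxy-3^6-(methoxymethoxy)-2-oxa-1(1,3),3(1,4)-dibenzenacyclopentadecaphane | COCOc1cc2cc(OC)c1Oc1cc(OC)cc(c1)CCCCCCCCCCCC2 | intermediate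
20 | 2-oxa-1(1,3),3(1,4)-dibenzenacyclopentadecaphane-1^5,3^2,3^6-triol (CNP0314249.0) | Oc1cc2cc(c1)Oc1c(O)cc(cc1O)CCCCCCCCCCCC2 | target

## Step count and risk

Total: 10 steps. Longest linear sequence: 9 steps (1 → 3 → 9 → 12 → 13 → 15 → 16 → 18 → 19 → 20; the branch 4 + 5 → 7 joins at step 3).

**Step 4 (key step).**
- Risk: capture of the ketene or of the enolised triketo ester by its own enol oxygen would lead to pyranones. The two termini may also fail to aromatise in unison, leaving half-folded material, and methoxide may cleave the triketone by a retro-Claisen reaction.
- Fallback: from 9, aromatise with the dioxinone rings intact. Et3N in CH2Cl2 lets the vinylogous enolate carbon C5 of each dioxinone add to the chain ketone and gives, after dehydration, 5,5'-(dodecane-1,12-diyl)bis(7-hydroxy-2,2-dimethyl-4H-1,3-benzodioxin-4-one) F1. In this mode the ester function stays tied up in the heterocycle, so neither a ketene nor a free triketo ester is present. Methanolysis of both acetonides (K2CO3 or NaOMe, MeOH) returns the route to 12.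

**Step 9.**
- Risk: slow oxidative addition at an iodide flanked by two donor substituents would let protodeiodination and intermolecular coupling overtake ring closure. Material that loses iodine is 16 and can be recycled.
- Fallback: reverse the polarity of the ether bond, from 16. Lithiation as in step 8, trapping with B(OMe)3 and oxidation in the same flask (H2O2, NaOH) give 4-[12-(3-hydroxy-5-methoxyphenyl)dodecyl]-2-methoxy-6-(methoxymethoxy)phenol F2. The unhindered ring A phenol is triflated selectively (PhNTf2, K2CO3) to 3-{12-[4-hydroxy-3-methoxy-5-(methoxymethoxy)phenyl]dodecyl}-5-methoxyphenyl trifluoromethanesulfonate F3. Palladium-catalysed C–O coupling of the hindered ring B phenol with the ring A triflate (Pd(OAc)2, t-BuXPhos, K3PO4, PhMe, 100 °C, high dilution) closes the ring and comes back to 19. In this variant the ether oxygen stems from the oxidation of ring B, not from the fold.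

**Step 8.**
- Risk: electrophilic iodination of the ring A phenoxide may compete with iodination of the aryllithium, and aggregation of the dianion may leave the lithiation incomplete.
- Fallback: from 16, mask the phenol as the triisopropylsilyl ether F4 (i-Pr3SiCl, imidazole, DMF). Lithiate between the ring B ethers (n-BuLi) and quench with I2 to give the iodide F5. Desilylation with Bu4NF returns to 18.

**Step 3.**
- Risk: the twofold acylation may stop after one terminus has reacted (poor solubility of 3 at low temperature, proton exchange once an adduct collapses), and amide base may attack the dioxinone carbonyl.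
- Fallback: from 3, drop the dioxinone mask for this bond. Methyl 3,5-dioxohexanoate (CC(=O)CC(=O)CC(=O)OC, two molecules for each molecule of 3) is converted by LiN(i-Pr)2 (3 equiv for each molecule of the ester) into its trilithium trianion F6, which is acylated at the terminal carbon by each amide group of 3. After acidic work-up this gives the bis(triketo ester) 11 directly. The route is rejoined at 11, which is aromatised to 12 by the Cs2CO3 and HCl stages of step 4.

## Further compounds

F1 | step 4 | 5,5'-(dodecane-1,12-diyl)bis(7-hydroxy-2,2-dimethyl-4H-1,3-benzodioxin-4-one) | CC1(C)OC(=O)c2c(CCCCCCCCCCCCc3cc(O)cc4OC(C)(C)OC(=O)c34)cc(O)cc2O1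
F2 | step 9 | 4-[12-(3-hydroxy-5-methoxyphenyl)dodecyl]-2-methoxy-6-(methoxymethoxy)phenol | COCOc1cc(CCCCCCCCCCCCc2cc(O)cc(OC)c2)cc(OC)c1O
F3 | step 9 | 3-{12-[4-hydroxy-3-methoxy-5-(methoxymethoxy)phenyl]dodecyl}-5-methoxyphenyl trifluoromethanesulfonate | COCOc1cc(CCCCCCCCCCCCc2cc(OS(=O)(=O)C(F)(F)F)cc(OC)c2)cc(OC)c1O
F4 | step 8 | triisopropyl(3-methoxy-5-{12-[3-methoxy-5-(methoxymethoxy)phenyl]dodecyl}phenoxy)silane | COCOc1cc(OC)cc(c1)CCCCCCCCCCCCc1cc(O[Si](C(C)C)(C(C)C)C(C)C)cc(OC)c1
F5 | step 8 | (3-{12-[4-iodo-3-methoxy-5-(methoxymethoxy)phenyl]dodecyl}-5-methoxyphenoxy)triisopropylsilane | COCOc1cc(CCCCCCCCCCCCc2cc(O[Si](C(C)C)(C(C)C)C(C)C)cc(OC)c2)cc(OC)c1I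
F6 | step 3 | trilithium trianion of methyl 3,5-dioxohexanoate | [Li+].[Li+].[Li+].C=C([O-])C=C([O-])C=C([O-])OC
A1 | alternative 1 | macrocyclic (E)-alkene, the tri-O-methyl ether of 20 with a double bond between the two chain carbons nearest ring B | COc1cc2cc(c1)Oc1c(OC)cc(cc1OC)/C=C/CCCCCCCCCC2
A2 | alternative 1 | 21-membered benzyl alkyl sulfone, SO2 between the two chain carbons nearest ring B, tri-O-methyl ether | COc1cc2cc(c1)Oc1c(OC)cc(cc1OC)CS(=O)(=O)CCCCCCCCCCC2
A3 | alternative 2 | 20 with both ring B hydroxyls as methyl ethers | COc1cc2cc(OC)c1Oc1cc(O)cc(c1)CCCCCCCCCCCC2
A4 | alternative 2 | 3-[12-(4-ethynyloxy-3,5-dimethoxyphenyl)dodecyl]cyclobut-2-en-1-one | O=C1CC(=C1)CCCCCCCCCCCCc1cc(OC)c(OC#C)c(OC)c1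
A5 | alternative 3 | macrocyclic 3-aryloxycyclohex-2-enone, ring B as its dimethyl ether (racemic) | COc1cc2cc(OC)c1OC1=CC(=O)CC(C1)CCCCCCCCCCCC2
A6 | alternative 3 | 3-chloro-5-[12-(4-hydroxy-3,5-dimethoxyphenyl)dodecyl]cyclohex-2-en-1-one (racemic) | ClC1=CC(=O)CC(C1)CCCCCCCCCCCCc1cc(OC)c(O)c(OC)c1
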